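(The constants are assumed.)

In a one-step world a reagent has one time constant and nothing to choose, but this flask has forks, so I follow one molecule through them.

    complex A ⇌ enzyme + target (K1 = 0.0057 M, k1 = 78 /s)
    complex B → enzyme + second product (k2 = 1500 /s)
    starting material + enzyme ⇌ complex A (K3 = 150 /M, k3 = 1.9 × 10⁵ /M/s)
    second substrate + enzyme ⇌ complex B (K4 = 130 /M, k4 = 1.9 × 10⁶ /M/s)

starting material 10 mM; second substrate 2.00 equiv; enzyme 0.014 mol%

- the form that holds most of the catalyst when 20% of the starting material are converted (complex A / enzyme / complex B)
- its share of the catalyst then
- apparent order in second substrate when 20% of the starting material are converted (percent change of the rate of making target for one percent more second substrate charged)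
- factor on the rate of making target when 20% of the starting material are converted if enzyme is charged twice over

A molecule of starting material in complex A goes forward with chance 0.0580, since it falls back faster than it moves on. A molecule of second substrate in complex B goes forward with chance 0.0931. That gives 16.0 for the selectivity factor, the binding rate constant times the forward chance for second substrate, divided by the same product for starting material. As long as target does not come back to the enzyme, the fraction of second substrate left is the fraction of starting material left raised to this power.

At the start, each free enzyme stands beside 1.41 in complex A and 2.36 in complex B, so target forms at 0.194 /min as a fraction of the charge. For 20% conversion, the power rule gives me an estimate of 2.79% of the charge of second substrate, which leaves target's return out. I therefore take 0.0657 in complex B per free enzyme as an estimate too, beside 1.15 in complex A, where target's return is counted. On these estimates the freed enzyme multiplies the rate by 2.15. Less starting material keeps 80.0% of that rate, and target's return multiplies what remains by 0.708. That last factor reaches zero with target at 46.1% of the charge, so I expect the run to stop there.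

My reckoning puts 51.9% of the catalyst in complex A, the resting state. It gives an order of −0.0297 in second substrate and a factor 2 for doubled enzyme, which multiplies the rate directly. The forecast says complex A at 52.6%, order −0.016 and factor 2, holding that the “remaining second substrate scales with the amount charged”. Its share and order differ from mine.

The flask gives complex A at 52.6%, enzyme 45.7%, complex B 1.61%, order −0.016 and factor 2.00. The path through complex B ran first, while second substrate lasted: the midpoint of its turnover up to 1.50 min came at 0.191 min, and second substrate stood at 2.07% of its charge after 0.750 min. Raised to the selectivity factor, the 96.8% of starting material left after 0.150 min gives 59.4%, and second substrate then stood at 59.0%. The path through complex A ran on, and after 15.0 min the flask held starting material 53.9% and target 46.1%.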